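**Retrosynthetic overview**
- Pendant cis-α-methyl-γ-lactone: made last, by Friedel–Crafts acylation of the free pyrrole α-carbon with (R)-methylsuccinic anhydride, then CBS reduction and lactonisation.
- Cyclohexane ring and fused lactone: closed together in one carbonylative step, in which the pyrrole β-carbon and CO add anti across an (E)-propenyl carbinol under divalent-palladium catalysis and the carbinol OH traps the acyl-palladium.
- Azepine ring: ring-closing metathesis of an N-pentenyl chain onto a 1,1-disubstituted olefin obtained by ketone methylenation.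
- Ethyl/OH stereodiad: Evans syn-aldol of a butanoyl oxazolidinone with crotonaldehyde, joined to the pyrrole through a Weinreb amide and 2-lithio-N-pentenylpyrrole.
- Ring order: pyrrole (bought) → azepine → cyclohexane and fused lactone (one operation) → pendant lactone.

Assumption: (R)-methylsuccinic acid, (R)-4-benzyloxazolidin-2-one and Tebbe reagent are taken as catalogue items. In the descriptions below, C-3 is the ethyl-bearing carbon, C-22 the O–CH of the fused lactone, C-21 the ring-fusion CH on the pyrrole side and C-26 the CH(CH3) of the fused lactone.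

**Route**

Step 1
Reactants: 1 pyrrole; 2 5-bromopent-1-ene
Product: 3 1-(pent-4-en-1-yl)-1H-pyrrole
Conditions: KOH (powder), DMSO, 23 °C
Reagents that add atoms: none
Why: N-alkylation (SN2) of the pyrrolide anion, which is N-selective in DMSO; no stereocentre is formed.

Step 2
Reactants: 4 (R)-4-benzyloxazolidin-2-one; 5 butanoyl chloride
Product: 6 (R)-4-benzyl-3-butanoyloxazolidin-2-one
Conditions: Et3N, DMAP (cat.), CH2Cl2, 0 → 23 °C
Reagents that add atoms: none
Why: DMAP-catalysed N-acylation of the oxazolidinone; the auxiliary stereocentre is untouched.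

Step 3
Reactants: 6 (R)-4-benzyl-3-butanoyloxazolidin-2-one; 7 (E)-but-2-enal
Product: 9 (R)-4-benzyl-3-[(2R,3S,4E)-2-ethyl-3-hydroxyhex-4-enoyl]oxazolidin-2-one, via Z-dibutylboron enolate 8 (not isolated)
Conditions: n-Bu2BOTf, i-Pr2NEt, CH2Cl2, 0 °C; then 7, −78 → 0 °C; then pH 7 buffer, MeOH, 30% H2O2, 0 °C
Reagents that add atoms: dibutylboron triflate, CCCCB(CCCC)OS(=O)(=O)C(F)(F)F (boron unit carried by 8 only)
Why: Evans syn-aldol reaction; the Z-boron enolate reacts through a Zimmerman–Traxler chair on the face left open by the (R)-benzyl group, which sets the 2R,3S syn diad (C-3 and C-22 of the target) by 1,2-addition to the enal.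

Step 4
Reactants: 9 (R)-4-benzyl-3-[(2R,3S,4E)-2-ethyl-3-hydroxyhex-4-enoyl]oxazolidin-2-one
Product: 10 (2R,3S,4E)-2-ethyl-3-hydroxy-N-methoxy-N-methylhex-4-enamide
Conditions: MeNH(OMe)·HCl, AlMe3, CH2Cl2, −15 → 0 °C; aq. HCl work-up
Reagents that add atoms: N,O-dimethylhydroxylamine hydrochloride, CNOC.Cl
Why: Weinreb transamidation by the aluminium amide, assisted by the free β-hydroxyl, removes the auxiliary without epimerising the α-centre.

Step 5
Reactants: 3 1-(pent-4-en-1-yl)-1H-pyrrole; 10 (2R,3S,4E)-2-ethyl-3-hydroxy-N-methoxy-N-methylhex-4-enamide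
Product: 12 (2R,3S,4E)-2-ethyl-3-hydroxy-1-[1-(pent-4-en-1-yl)-1H-pyrrol-2-yl]hex-4-en-1-one, via 2-lithio-1-(pent-4-en-1-yl)pyrrole 11 (not isolated)
Conditions: 3 (2.6 equiv), n-BuLi, TMEDA, THF–hexane, 0 °C; then 10, THF, −78 → −20 °C; sat. NH4Cl
Reagents that add atoms: n-butyllithium, [Li]CCCC (lithium carried by 11 only)
Why: α-lithiation of the N-alkylpyrrole followed by Weinreb ketone synthesis; the first equivalent only forms the lithium alkoxide, and the chelated tetrahedral intermediate prevents over-addition and protects the α-stereocentre until the quench.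

Step 6
Reactants: 12 (2R,3S,4E)-2-ethyl-3-hydroxy-1-[1-(pent-4-en-1-yl)-1H-pyrrol-2-yl]hex-4-en-1-one
Product: 13 (3S,4S,5E)-3-ethyl-2-[1-(pent-4-en-1-yl)-1H-pyrrol-2-yl]hepta-1,5-dien-4-ol
Conditions: Tebbe reagent Cp2Ti(μ-Cl)(μ-CH2)AlMe2 (2.5 equiv), pyridine (cat.), THF, −40 → 0 °C; aq. NaOH
Reagents that add atoms: Tebbe reagent, C[Al-]1(C)C[Ti]([Cl+]1)(C1C=CC=C1)C1C=CC=C1
Why: Tebbe methylenation; the titanium methylidene olefinates even the amide-like 2-acylpyrrole ketone under non-basic conditions, so the α-stereocentre is not epimerised, and the free OH is carried as its titanium alkoxide (hence the excess).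

Step 7
Reactants: 13 (3S,4S,5E)-3-ethyl-2-[1-(pent-4-en-1-yl)-1H-pyrrol-2-yl]hepta-1,5-dien-4-ol
Product: 14 (3S,4S,5E)-3-(6,7-dihydro-5H-pyrrolo[1,2-a]azepin-9-yl)hept-5-en-4-ol
Conditions: second-generation Grubbs catalyst RuCl2(=CHPh)(PCy3)(H2IMes) (7 mol %), toluene (2 mM), 60 °C, Ar sparge
Reagents that add atoms: none
Why: Ring-closing metathesis of the terminal olefin onto the 1,1-disubstituted olefin gives the seven-membered ring with its trisubstituted double bond; the (E)-propenyl group should stay a spectator because closure onto it would need a ten-membered ring, and no stereocentre is touched.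

Step 8
Reactants: 14 (3S,4S,5E)-3-(6,7-dihydro-5H-pyrrolo[1,2-a]azepin-9-yl)hept-5-en-4-ol
Product: 15 tetracyclic lactone core (the target with H at the free pyrrole α-carbon; C-3 S; C-22 R; C-21 S; C-26 R)
Conditions: PdCl2(MeCN)2 (10 mol %), CuCl2 (3 equiv), NaOAc (3 equiv), CO (1 atm), THF–MeCN, 23 °C
Reagents that add atoms: carbon monoxide, [C-]#[O+]
Why: Proposed new method: the PdCl2-bound (E)-propenyl group is attacked anti to palladium by the pyrrole β-carbon (6-exo, Friedel–Crafts-type), the σ-alkylpalladium held by the neighbouring OH inserts CO with retention and the OH captures the acylpalladium as the γ-lactone, so anti addition across the E olefin places CH3 trans to the pyrrole-bearing carbon (C-26 R) while the allylic OH (inside-alkoxy or chelate arrangement, as in related hydroxy-alkene carbonylations) directs the cis ring fusion (C-21 S), and zerovalent palladium is reoxidised by CuCl2; the closest known reaction types are the palladium-catalysed cyclisation/carboalkoxylation of alkenyl indoles and the Semmelhack–Tamaru carbonylative lactonisation of hydroxy alkenes.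

Step 9
Reactants: 16 (R)-2-methylbutanedioic acid
Product: 17 (3R)-3-methyloxolane-2,5-dione
Conditions: AcCl, 55 °C; evaporate
Reagents that add atoms: none
Why: Cyclodehydration of the 1,4-diacid by acetyl chloride under acidic, non-enolising conditions leaves the stereocentre intact.

Step 10
Reactants: 15 tetracyclic lactone core; 17 (3R)-3-methyloxolane-2,5-dione
Product: 19 methyl (2R)-2-methyl-4-oxo-4-(tetracyclic core 15-yl)butanoate (acyl group on the former free pyrrole α-carbon), via keto acid 18 (not isolated)
Conditions: Et2AlCl (2.5 equiv), CH2Cl2, −40 → 0 °C; cold 0.5 M HCl work-up; then TMSCHN2, toluene–MeOH, 0 °C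
Reagents that add atoms: (trimethylsilyl)diazomethane, C[Si](C)(C)C=[N+]=[N-]
Why: Friedel–Crafts acylation at the only free pyrrole α-position, in which the arene attacks the less hindered CH2–C=O of the anhydride so that CH3 ends up next to the carboxyl, with Et2AlCl removing the proton as ethane so that no HCl meets the vinylpyrrole; the acid is then methylated with TMSCHN2.

Step 11
Reactants: 19 methyl (2R)-2-methyl-4-oxo-4-(tetracyclic core 15-yl)butanoate
Product: 21 CNP0324368.1, via hydroxy ester 20 (not isolated)
Conditions: (S)-Me-CBS oxazaborolidine (0.5 equiv), catecholborane (2 equiv), toluene, −78 → −30 °C; MeOH; then imidazole, toluene, 50 °C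
Reagents that add atoms: none
Why: Corey–Bakshi–Shibata reduction, in which the (S)-oxazaborolidine delivers hydride with the pyrrolyl group as the large substituent to give the R carbinol while catecholborane leaves the olefin and the fused lactone alone, followed by 5-exo lactonisation onto the methyl ester to give the cis (R,R) pendant lactone whose CH3 centre comes from (R)-methylsuccinic acid.

**Compound list**

1 | pyrrole | c1cc[nH]c1 | starting material
2 | 5-bromopent-1-ene | C=CCCCBr | starting material
3 | 1-(pent-4-en-1-yl)-1H-pyrrole | C=CCCCn1cccc1 | intermediate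
4 | (R)-4-benzyloxazolidin-2-one | O=C1N[C@H](Cc2ccccc2)CO1 | starting material
5 | butanoyl chloride | CCCC(=O)Cl | starting material
6 | (R)-4-benzyl-3-butanoyloxazolidin-2-one | CCCC(=O)N1[C@H](Cc2ccccc2)COC1=O | intermediate
7 | (E)-but-2-enal (crotonaldehyde) | C/C=C/C=O | starting material
8 | Z-dibutylboron enolate of 6 | CC/C=C(\OB(CCCC)CCCC)N1[C@H](Cc2ccccc2)COC1=O | intermediate
9 | (R)-4-benzyl-3-[(2R,3S,4E)-2-ethyl-3-hydroxyhex-4-enoyl]oxazolidin-2-one | CC[C@H]([C@@H](O)/C=C/C)C(=O)N1[C@H](Cc2ccccc2)COC1=O | intermediate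
10 | (2R,3S,4E)-2-ethyl-3-hydroxy-N-methoxy-N-methylhex-4-enamide | CC[C@H]([C@@H](O)/C=C/C)C(=O)N(C)OC | intermediate
11 | 2-lithio-1-(pent-4-en-1-yl)pyrrole | [Li]c1cccn1CCCC=C | intermediate
12 | (2R,3S,4E)-2-ethyl-3-hydroxy-1-[1-(pent-4-en-1-yl)-1H-pyrrol-2-yl]hex-4-en-1-one | CC[C@H]([C@@H](O)/C=C/C)C(=O)c1cccn1CCCC=C | intermediate
13 | (3S,4S,5E)-3-ethyl-2-[1-(pent-4-en-1-yl)-1H-pyrrol-2-yl]hepta-1,5-dien-4-ol | CC[C@H]([C@@H](O)/C=C/C)C(=C)c1cccn1CCCC=C | intermediate
14 | (3S,4S,5E)-3-(6,7-dihydro-5H-pyrrolo[1,2-a]azepin-9-yl)hept-5-en-4-ol | CC[C@H]([C@@H](O)/C=C/C)C1=CCCCn2cccc12 | intermediate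
15 | tetracyclic lactone core: pyrrolo[1,2-a]azepine fused to a cyclohexane carrying ethyl (S) and a cis-fused α-methyl-γ-lactone (O–CH R, ring-fusion CH S, CH(CH3) R); the target with H at the pyrrole α-carbon | CC[C@H]1C2=CCCCn3ccc(c32)[C@H]2[C@@H]1OC(=O)[C@@H]2C | intermediate
16 | (R)-2-methylbutanedioic acid ((R)-methylsuccinic acid) | C[C@H](CC(=O)O)C(=O)O | starting material
17 | (3R)-3-methyloxolane-2,5-dione ((R)-methylsuccinic anhydride) | C[C@@H]1CC(=O)OC1=O | intermediate
18 | (2R)-2-methyl-4-oxo-4-(tetracyclic core 15-yl)butanoic acid, acyl group on the pyrrole α-carbon | CC[C@H]1C2=CCCCn3c(C(=O)C[C@@H](C)C(=O)O)cc(c32)[C@H]2[C@@H]1OC(=O)[C@@H]2C | intermediate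
19 | methyl ester of 18 | CC[C@H]1C2=CCCCn3c(C(=O)C[C@@H](C)C(=O)OC)cc(c32)[C@H]2[C@@H]1OC(=O)[C@@H]2C | intermediate
20 | methyl (2R,4R)-4-hydroxy-2-methyl-4-(tetracyclic core 15-yl)butanoate | CC[C@H]1C2=CCCCn3c([C@H](O)C[C@@H](C)C(=O)OC)cc(c32)[C@H]2[C@@H]1OC(=O)[C@@H]2C | intermediate
21 | CNP0324368.1 | CC[C@H]1C2=CCCCn3c([C@H]4C[C@@H](C)C(=O)O4)cc(c32)[C@H]2[C@@H]1OC(=O)[C@@H]2C | target

**Step count**

Total steps: 11. Longest linear sequence: 9 steps (steps 2, 3, 4, 5, 6, 7, 8, 10 and 11, from (R)-4-benzyloxazolidin-2-one).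

**Steps most likely to fail, with fallbacks**

Step 8 is the main risk. The pyrrole β-carbon may add to the wrong olefin face and give the C-21 epimer, β-hydride elimination may outrun CO insertion, and CuCl2 may chlorinate or oxidise the electron-rich pyrrole at its free α-position. The fallback sets out from 14 and comes back to the route at 15. Compound 14 is esterified with methacryloyl chloride (Et3N, DMAP) to the methacrylate F1. Ring-closing metathesis with the second-generation Hoveyda–Grubbs catalyst RuCl2(=CH-C6H4-2-O-i-Pr)(H2IMes) expels propene and gives the α-methylbutenolide F2. An intramolecular Friedel–Crafts conjugate addition of the pyrrole β-carbon to the butenolide (Sc(OTf)3, MeCN) can then only give the cis-fused lactone, and brief DBU treatment settles the α-methyl group in the more stable position trans to the pyrrole-bearing carbon, which is 15. No other epimerisable lactone is present at that stage.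

Step 7 is the second risk. The free allylic alcohol and its propenyl group may take part in the metathesis (ethenolysis to a vinyl group, ten-membered closure, ruthenium hydride isomerisation to a ketone). The fallback sets out from 13 and comes back at 14. The alcohol is silylated (Et3SiCl, imidazole) to the triethylsilyl ether F3, whose bulky allylic OSiEt3 group makes the propenyl olefin a spectator. The same metathesis then gives the silylated azepine F4, and TBAF in THF releases 14.

Step 11 is the third risk. The ketone is a vinylogous amide and may reduce slowly or be over-reduced, and the pyrrolyl carbinol can ionise and lose its configuration. The fallback sets out from 15 and comes back at 21 without an acylpyrrole. Vilsmeier formylation (POCl3, DMF) gives the pyrrole aldehyde F5. Allylboration with 2-(ethoxycarbonyl)allylboronic acid pinacol ester under (R)-TRIP phosphoric acid catalysis (the enantiomer that gives R carbinols from aryl aldehydes), with lactonisation and loss of ethanol, gives the α-methylene lactone F6. Conjugate reduction with Stryker reagent [(Ph3P)CuH]6 and t-BuOH protonates the enolate anti to the pyrrolyl group and gives the cis lactone 21, leaving the vinylpyrrole olefin alone.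

Further compounds
F1 | step 8 | methacrylate ester of 14 (stereocentres as in 14) | CC[C@H]([C@@H](OC(=O)C(C)=C)/C=C/C)C1=CCCCn2cccc12
F2 | step 8 | 3-methyl-2(5H)-furanone carrying at C-5 the 1-(6,7-dihydro-5H-pyrrolo[1,2-a]azepin-9-yl)propyl group (stereocentres as in 14) | CC[C@H]([C@H]1OC(=O)C(C)=C1)C1=CCCCn2cccc12
F3 | step 7 | triethylsilyl ether of 13 | CC[C@H]([C@@H](O[Si](CC)(CC)CC)/C=C/C)C(=C)c1cccn1CCCC=C
F4 | step 7 | triethylsilyl ether of 14 | CC[C@H]([C@@H](O[Si](CC)(CC)CC)/C=C/C)C1=CCCCn2cccc12
F5 | step 11 | pyrrole α-carbaldehyde of 15 | CC[C@H]1C2=CCCCn3c(C=O)cc(c32)[C@H]2[C@@H]1OC(=O)[C@@H]2C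
F6 | step 11 | (R)-α-methylene-γ-butyrolactone on the pyrrole α-carbon of 15 | CC[C@H]1C2=CCCCn3c([C@H]4CC(=C)C(=O)O4)cc(c32)[C@H]2[C@@H]1OC(=O)[C@@H]2C
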